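The quinone (ring A) is disconnected at Q1–Q2. Its two ring-fusion carbons, aryloxy-bearing Q5 and CH2CH2-bearing Q6, are adjacent and so map onto the substituted C=C of a cyclobutenedione, while the two CH carbons Q2 and Q3 map onto an ethynyl group. Heating a macrocyclic 4-ethynyl-4-hydroxycyclobutenone opens the four-membered ring to a vinylketene that closes on the alkyne terminus, so ring A grows inside the preformed 18-membered ring without changing its size. The precursor is the racemic ethynyl carbinol of a macrocyclic 3-aryloxy-4-alkylcyclobutenedione, itself closed by attack of the ring D phenol on a chlorocyclobutenedione; ring C is carried as a benzyl ether.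

Key step: step 12

Labels: ring A is the quinone (Q1 and Q4 carbonyl carbons, Q2 the methoxy carbon, Q3 the CH, Q5 the aryloxy carbon, Q6 the carbon bearing the CH2CH2 bridge); ring B is the para-phenylene, ring C the 1,2,4-trisubstituted phenol ring, ring D the meta-phenylene.

Remark on the chemistry: the ring C phenol is carried as a benzyl ether and the ring D phenol as a methoxymethyl ether, because the aqueous acid that turns the squarate adduct into the vinylogous acid should free the ring D phenol and nothing else. The target has no stereocentre; carbinols 16 and 21 are racemic.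

Step 1
Reactants: 1 tyrosol, 4-(2-hydroxyethyl)phenol
Product: 3 4-[2-(tert-butyldimethylsilyloxy)ethyl]phenol, via bis-silyl ether 2 (not isolated)
Conditions: TBSCl (2.2 equiv), imidazole, DMF, rt; then K2CO3, MeOH, rt
Reagents that add atoms: tert-butyldimethylsilyl chloride, CC(C)(C)[Si](C)(C)Cl
Why: Silylation of both hydroxyls followed by carbonate methanolysis, which cleaves aryl but not alkyl silyl ethers, should leave only the primary alcohol protected (silyl protection and selective desilylation).

Step 2
Reactants: 4 3-bromo-4-hydroxybenzaldehyde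
Product: 5 4-(benzyloxy)-3-bromobenzaldehyde
Conditions: BnBr, K2CO3, DMF, rt
Reagents that add atoms: benzyl bromide, BrCc1ccccc1
Why: Williamson etherification of an acidic para-formyl phenol is routine and installs an acid-stable, base-stable phenol protecting group.

Step 3
Reactants: 3 4-[2-(tert-butyldimethylsilyloxy)ethyl]phenol; 5 4-(benzyloxy)-3-bromobenzaldehyde
Product: 6 4-(benzyloxy)-3-{4-[2-(tert-butyldimethylsilyloxy)ethyl]phenoxy}benzaldehyde
Conditions: CuI (10 mol%), N,N-dimethylglycine hydrochloride (30 mol%), Cs2CO3, 1,4-dioxane, 100 °C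
Reagents that add atoms: none
Why: Ligand-promoted Ullmann diaryl ether coupling tolerates the aldehyde, the benzyl ether and the alkyl silyl ether and accepts bromides ortho to an alkoxy group.

Step 4
Reactants: 6 4-(benzyloxy)-3-{4-[2-(tert-butyldimethylsilyloxy)ethyl]phenoxy}benzaldehyde
Product: 7 1-(benzyloxy)-2-{4-[2-(tert-butyldimethylsilyloxy)ethyl]phenoxy}-4-ethenylbenzene
Conditions: Ph3PCH3Br, KOtBu, THF, 0 °C to rt
Reagents that add atoms: methyltriphenylphosphonium bromide, C[P+](c1ccccc1)(c1ccccc1)c1ccccc1.[Br-]
Why: Wittig methylenation of an aryl aldehyde is reliable and supplies the second carbon of the C–D ethylene bridge.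

Step 5
Reactants: 8 3-bromophenol
Product: 9 1-bromo-3-(methoxymethoxy)benzene
Conditions: MOMCl, iPr2NEt, CH2Cl2, 0 °C to rt
Reagents that add atoms: chloromethyl methyl ether, COCCl
Why: O-alkylation of the phenol gives an acetal that survives borane, palladium, fluoride and organolithium chemistry and is later removed by the acid of step 9.

Step 6
Reactants: 7 1-(benzyloxy)-2-{4-[2-(tert-butyldimethylsilyloxy)ethyl]phenoxy}-4-ethenylbenzene; 9 1-bromo-3-(methoxymethoxy)benzene
Product: 11 B–C–D silyl ether, the bibenzyl in which the styrene carbons of 7 have become the CH2CH2 link to the 3-(methoxymethoxy)phenyl ring D, via alkylborane 10 (not isolated)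
Conditions: 9-BBN, THF, rt; then 9, PdCl2(dppf) ([1,1'-bis(diphenylphosphino)ferrocene]dichloropalladium, 5 mol%), aq K3PO4, DMF, 60 °C
Reagents that add atoms: none
Why: Anti-Markovnikov hydroboration of the styrene and B-alkyl Suzuki–Miyaura coupling with the aryl bromide should give the saturated bridge directly, so no hydrogenation endangers the benzyl ether.

Step 7
Reactants: 11 B–C–D silyl ether
Product: 12 B–C–D alcohol, 2-[4-(2-benzyloxy-5-{2-[3-(methoxymethoxy)phenyl]ethyl}phenoxy)phenyl]ethanol
Conditions: TBAF, THF, 0 °C to rt
Reagents that add atoms: none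
Why: Fluoride desilylation of a primary alkyl silyl ether leaves the benzyl and methoxymethyl ethers untouched.

Step 8
Reactants: 12 B–C–D alcohol
Product: 13 B–C–D iodide, the 2-arylethyl iodide of 12
Conditions: I2, PPh3, imidazole, CH2Cl2, 0 °C to rt
Reagents that add atoms: iodine, II
Why: Appel-type iodination converts the primary alcohol into the iodide under buffered conditions that spare the acetal.

Step 9
Reactants: 13 B–C–D iodide; 14 diisopropyl squarate
Product: 18 seco acid, 3-hydroxy-4-(2-arylethyl)cyclobut-3-ene-1,2-dione with free ring D phenol and ring C benzyl ether, via alkyllithium 15 (not isolated), via squarate adduct 16 (not isolated), via isopropoxy dione 17 (not isolated)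
Conditions: t-BuLi (2.1 equiv), Et2O, −78 °C; 14, THF, −78 °C; then 6 M aq HCl, THF, 45 °C
Reagents that add atoms: water, O
Why: Iodine–lithium exchange and 1,2-addition of the primary alkyllithium to the squarate ester, followed by acid-mediated rearrangement to the 3-alkyl-4-isopropoxycyclobutenedione, hydrolysis of the vinylogous ester and acetal cleavage, should deliver the vinylogous acid and the ring D phenol in one operation while the benzyl ether survives.

Step 10
Reactants: 18 seco acid
Product: 20 macrocyclic cyclobutenedione, 18-membered ring in which C3 of the cyclobut-3-ene-1,2-dione carries the ring D oxygen and C4 the CH2CH2 link to ring B, via chloro dione 19 (not isolated)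
Conditions: (COCl)2, DMF (cat.), CH2Cl2, 0 °C to rt; concentrate; then slow addition to iPr2NEt, CH2Cl2, rt (1 mM)
Reagents that add atoms: none
Why: The strongly acidic vinylogous acid is converted into its chloride much faster than an un-ionised phenol is acylated, and addition–elimination of the phenol on the chlorocyclobutenedione under high dilution is an acyl-substitution-like macro-etherification.

Step 11
Reactants: 20 macrocyclic cyclobutenedione
Product: 21 macrocyclic 4-ethynyl-4-hydroxycyclobutenone, racemic carbinol, ring C as benzyl ether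
Conditions: HC≡CMgBr, THF, −78 to −40 °C; aq NH4Cl
Reagents that add atoms: ethynylmagnesium bromide, C#C[Mg]Br
Why: 1,2-Addition of the alkynyl Grignard reagent should occur at the ketone-like carbonyl next to the aryloxy carbon (the other carbonyl is a vinylogous ester), giving a racemic carbinol; the other regioisomer would converge in step 12.

Step 12
Reactants: 21 macrocyclic 4-ethynyl-4-hydroxycyclobutenone
Product: 22 macrocyclic 2-aryloxy-3-alkyl-1,4-benzoquinone, the O-benzyl target lacking the Q2 methoxy group
Conditions: PhMe (5 mM), 110 °C, argon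
Reagents that add atoms: none
Why: Thermal conrotatory four-electron opening of the cyclobutenone, with the donor hydroxyl turning outward and the ethynyl group inward, should give a (2-ethynylvinyl)ketene in which the Q6–Q5 unit is held s-cis because both atoms are tied into the macrocycle. The ketene carbon (Q1) then bonds to the alkyne terminus (Q2), closing ring A in the six-membered (endo) mode to a diradical with a σ-radical at Q3 and an oxygen-delocalised radical at Q4, and transfer of the hydroxyl hydrogen to Q3 gives the quinone. The closest known reaction is the Moore rearrangement of 4-alkynyl-4-hydroxycyclobutenones to 1,4-benzoquinones. No stereocentre is formed and the racemic carbinol centre is destroyed. The step needs six- over five-membered closure (quinone rather than alkylidenecyclopentenedione), which the hydrogen-terminated alkyne secures because the exocyclic vinyl radical of the five-membered path would be unstabilised, and it needs the outward rotation of the hydroxyl, which its donor character secures. The macrocycle stays 18-membered because Q5 and Q6 remain adjacent, and the regiochemistry of step 11 is irrelevant because Q2 and Q3 are both CH.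

Step 13
Reactants: 22 macrocyclic 2-aryloxy-3-alkyl-1,4-benzoquinone
Product: 23 O-benzyl target, the 2-methoxy-5-aryloxy-6-alkyl-1,4-benzoquinone with ring C as benzyl ether
Conditions: ZnCl2, MeOH, O2 (1 atm), 40 °C
Reagents that add atoms: methanol, CO
Why: Lewis-acid-promoted conjugate addition of methanol to the enone of the more electrophilic Q4 carbonyl (the Q1 carbonyl is deactivated as a vinylogous ester by the Q5 aryloxy group) should place the methoxy group on the unsubstituted Q2, and oxygen reoxidises the hydroquinone (oxidative nucleophilic addition to a quinone, as in the conversion of alkoxyquinones into 2,5-dialkoxyquinones).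

Step 14
Reactants: 23 O-benzyl target
Product: 25 target quinone CNP0332646.0, via hydroquinone 24 (not isolated)
Conditions: H2 (1 atm), Pd/C, EtOAc, rt; then air, rt
Reagents that add atoms: none
Why: Hydrogenolysis cleaves the benzyl aryl ether while the quinone rests as its hydroquinone, and admission of air over the palladium catalyst dehydrogenates this electron-rich hydroquinone back to the quinone without touching the ring C phenol (hydrogenolytic debenzylation and aerobic reoxidation).

Compound list
1 | tyrosol, 4-(2-hydroxyethyl)phenol | OCCc1ccc(O)cc1 | starting material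
2 | bis-silyl ether of tyrosol, tert-butyl{2-[4-(tert-butyldimethylsilyloxy)phenyl]ethoxy}dimethylsilane | CC(C)(C)[Si](C)(C)OCCc1ccc(O[Si](C)(C)C(C)(C)C)cc1 | intermediate
3 | 4-[2-(tert-butyldimethylsilyloxy)ethyl]phenol | CC(C)(C)[Si](C)(C)OCCc1ccc(O)cc1 | intermediate
4 | 3-bromo-4-hydroxybenzaldehyde | O=Cc1ccc(O)c(Br)c1 | starting material
5 | 4-(benzyloxy)-3-bromobenzaldehyde | O=Cc1ccc(OCc2ccccc2)c(Br)c1 | intermediate
6 | 4-(benzyloxy)-3-{4-[2-(tert-butyldimethylsilyloxy)ethyl]phenoxy}benzaldehyde | CC(C)(C)[Si](C)(C)OCCc1ccc(Oc2cc(C=O)ccc2OCc2ccccc2)cc1 | intermediate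
7 | 1-(benzyloxy)-2-{4-[2-(tert-butyldimethylsilyloxy)ethyl]phenoxy}-4-ethenylbenzene | CC(C)(C)[Si](C)(C)OCCc1ccc(Oc2cc(C=C)ccc2OCc2ccccc2)cc1 | intermediate
8 | 3-bromophenol | Oc1cccc(Br)c1 | starting material
9 | 1-bromo-3-(methoxymethoxy)benzene | COCOc1cccc(Br)c1 | intermediate
10 | alkylborane, 9-(2-arylethyl)-9-borabicyclo[3.3.1]nonane from 7 | CC(C)(C)[Si](C)(C)OCCc1ccc(Oc2cc(CCB3C4CCCC3CCC4)ccc2OCc2ccccc2)cc1 | intermediate
11 | B–C–D silyl ether | CC(C)(C)[Si](C)(C)OCCc1ccc(Oc2cc(CCc3cccc(OCOC)c3)ccc2OCc2ccccc2)cc1 | intermediate
12 | B–C–D alcohol | OCCc1ccc(Oc2cc(CCc3cccc(OCOC)c3)ccc2OCc2ccccc2)cc1 | intermediate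
13 | B–C–D iodide | ICCc1ccc(Oc2cc(CCc3cccc(OCOC)c3)ccc2OCc2ccccc2)cc1 | intermediate
14 | diisopropyl squarate | CC(C)OC1=C(OC(C)C)C(=O)C1=O | starting material
15 | alkyllithium from 13 | [Li]CCc1ccc(Oc2cc(CCc3cccc(OCOC)c3)ccc2OCc2ccccc2)cc1 | intermediate
16 | squarate adduct, 4-hydroxy-2,3-diisopropoxy-4-(2-arylethyl)cyclobut-2-en-1-one (racemic) | CC(C)OC1=C(OC(C)C)C(O)(CCc2ccc(Oc3cc(CCc4cccc(OCOC)c4)ccc3OCc3ccccc3)cc2)C1=O | intermediate
17 | isopropoxy dione, 3-isopropoxy-4-(2-arylethyl)cyclobut-3-ene-1,2-dione | CC(C)OC1=C(CCc2ccc(Oc3cc(CCc4cccc(OCOC)c4)ccc3OCc3ccccc3)cc2)C(=O)C1=O | intermediate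
18 | seco acid, 3-hydroxy-4-(2-arylethyl)cyclobut-3-ene-1,2-dione with free ring D phenol | OC1=C(CCc2ccc(Oc3cc(CCc4cccc(O)c4)ccc3OCc3ccccc3)cc2)C(=O)C1=O | intermediate
19 | chloro dione, 3-chloro-4-(2-arylethyl)cyclobut-3-ene-1,2-dione with free ring D phenol | ClC1=C(CCc2ccc(Oc3cc(CCc4cccc(O)c4)ccc3OCc3ccccc3)cc2)C(=O)C1=O | intermediate
20 | macrocyclic 3-aryloxy-4-alkylcyclobutenedione, ring C as benzyl ether | O=C1C(=O)C2=C1Oc1cccc(c1)CCc1ccc(OCc3ccccc3)c(c1)Oc1ccc(CC2)cc1 | intermediate
21 | macrocyclic 4-ethynyl-4-hydroxycyclobutenone, racemic, ring C as benzyl ether | C#CC1(O)C(=O)C2=C1Oc1cccc(c1)CCc1ccc(OCc3ccccc3)c(c1)Oc1ccc(CC2)cc1 | intermediate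
22 | macrocyclic 2-aryloxy-3-alkyl-1,4-benzoquinone, ring C as benzyl ether | O=C1C=CC(=O)C2=C1CCc1ccc(cc1)Oc1cc(ccc1OCc3ccccc3)CCc1cccc(c1)O2 | intermediate
23 | O-benzyl target, 2-methoxy-5-aryloxy-6-alkyl-1,4-benzoquinone | COC1=CC(=O)C2=C(CCc3ccc(cc3)Oc3cc(ccc3OCc4ccccc4)CCc3cccc(c3)O2)C1=O | intermediate
24 | hydroquinone of the target | COc1cc(O)c2c(CCc3ccc(cc3)Oc3cc(ccc3O)CCc3cccc(c3)O2)c1O | intermediate
25 | target quinone CNP0332646.0 (no stereocentre) | COC1=CC(=O)C2=C(CCc3ccc(cc3)Oc3cc(ccc3O)CCc3cccc(c3)O2)C1=O | target

Total step count: 14 steps.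
Longest linear sequence: 12 steps (steps 1, 3, 4 and 6 to 14 from tyrosol; the same length from 3-bromo-4-hydroxybenzaldehyde through steps 2, 3, 4 and 6 to 14).

Steps most likely to fail

Step 12. The ketene may close on the inner alkyne carbon in the five-membered mode, or the macrocycle may slow the ring opening enough for intermolecular capture of the ketene to compete. The fallback replaces the diradical closure by a six-electron electrocyclisation. It sets out from macrocyclic cyclobutenedione 20: vinylmagnesium bromide in THF at −78 °C should give the macrocyclic 4-ethenyl-4-hydroxycyclobutenone F1. Heating this in toluene opens it to a dienylketene that electrocyclises and tautomerises to the macrocyclic hydroquinone F2. Oxidation of F2 with Ag2O (ring C is still protected) returns to the route at quinone 22.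

Step 10. Intermolecular etherification may outrun ring closure, and the free ring D phenol may be acylated while the chloride is being made. The fallback keeps the phenol masked until the moment of closure. It sets out from seco acid 18: TBSCl and imidazole silylate both acidic hydroxyls to give the bis-silyl seco compound F3. Oxalyl chloride with catalytic DMF converts only the vinylogous silyl ester into the chloride, giving the silyl-protected chloro dione F4. Slow addition of F4 to anhydrous CsF in acetonitrile releases the phenoxide at low stationary concentration and should close the ring, returning to the route at 20.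

Step 13. Methanol may attack Q5 and expel the ring D aryloxide, opening the macrocycle by vinylogous transesterification, or reoxidation by oxygen may lag and stall the addition. The fallback brings in the Q2 oxygen with a non-exchanging nucleophile and methylates afterwards. It sets out from quinone 22: Thiele–Winter acetoxylation (Ac2O, catalytic H2SO4, rt) should give the triacetoxyarene F5 with acetoxy groups on Q1, Q2 and Q4. Methanolysis with K2CO3 in methanol under air gives the 2-hydroxyquinone F6. O-Methylation of F6 with Me2SO4 and K2CO3 in acetone returns to the route at 23.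

Further compounds
F1 | step 12 | macrocyclic 4-ethenyl-4-hydroxycyclobutenone, racemic, ring C as benzyl ether | C=CC1(O)C(=O)C2=C1Oc1cccc(c1)CCc1ccc(OCc3ccccc3)c(c1)Oc1ccc(CC2)cc1
F2 | step 12 | macrocyclic 2-aryloxy-3-alkylhydroquinone, ring C as benzyl ether | Oc1ccc(O)c2c1CCc1ccc(cc1)Oc1cc(ccc1OCc3ccccc3)CCc1cccc(c1)O2
F3 | step 10 | bis-silyl seco compound, vinylogous silyl ester and ring D aryl silyl ether of 18 | CC(C)(C)[Si](C)(C)OC1=C(CCc2ccc(Oc3cc(CCc4cccc(O[Si](C)(C)C(C)(C)C)c4)ccc3OCc3ccccc3)cc2)C(=O)C1=O
F4 | step 10 | chloro dione with ring D phenol as tert-butyldimethylsilyl ether | ClC1=C(CCc2ccc(Oc3cc(CCc4cccc(O[Si](C)(C)C(C)(C)C)c4)ccc3OCc3ccccc3)cc2)C(=O)C1=O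
F5 | step 13 | macrocyclic triacetoxyarene, acetoxy groups on Q1, Q2 and Q4, ring C as benzyl ether | CC(=O)Oc1cc(OC(C)=O)c2c(c1OC(C)=O)CCc1ccc(cc1)Oc1cc(ccc1OCc3ccccc3)CCc1cccc(c1)O2
F6 | step 13 | macrocyclic 2-hydroxy-5-aryloxy-6-alkyl-1,4-benzoquinone, hydroxyl on Q2, ring C as benzyl ether | O=C1C(O)=CC(=O)C2=C1CCc1ccc(cc1)Oc1cc(ccc1OCc3ccccc3)CCc1cccc(c1)O2
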